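**Retrosynthetic overview**
- The target is a methylene-bridged trimer with no stereocentres: ring A (butyryl-filicinic acid), ring B (butyryl-phloroglucinol) and ring C (propionyl-filicinic acid). The last bond made is the C–acyl bond of ring B (Friedel–Crafts).
- The feature the strategy rests on: the five-carbon run bridge CH2 – ring B carbon – ring B C(OH) – ring B carbon – bridge CH2 is the skeleton of penta-1,4-dien-3-one. The other three ring B carbons (C–OH, CH, C–OH) are a malonyl unit.
- Key disconnection: ring B is opened at the two bonds between its bridge-bearing carbons and the outer C–OH carbons, giving a 1,5-bis(acyltrione)pentan-3-one and methyl malonyl chloride ([3+3] benzannulation).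
- The pentanone comes from two successive Michael additions of the two acylfilicinic acids to divinyl ketone, released from 1,5-dichloropentan-3-one. Each acylfilicinic acid comes from phloroglucinol by Friedel–Crafts acylation and gem-dimethylation.
- Ring order: rings A and C first (dearomatised phloroglucinols), then ring B by annulation, then ring B acylation.

Key step: step 7

Remark on the chemistry: the acyltrione rings are drawn throughout in the dienol tautomer used for the target. The Michael adducts may sit partly as cyclic hemiketals of the chain ketone, which reopen under the basic conditions of the following steps. They are therefore worked up cold at about pH 4 and used without delay.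

**Route**

Step 1
Reactants: 1 phloroglucinol; 2 butyryl chloride
Product: 3 1-(2,4,6-trihydroxyphenyl)butan-1-one (butyrylphloroglucinol)
Conditions: AlCl3, PhNO2–CH2Cl2, 0 °C → rt; ice/HCl
Reagents that add atoms: butyryl chloride (2), CCCC(=O)Cl
Why: Friedel–Crafts C-acylation of phloroglucinol should stop at the mono-ketone because the first acyl group, chelated to aluminium, deactivates the ring.

Step 2
Reactants: 3 butyrylphloroglucinol; 4 iodomethane
Product: 5 butyrylfilicinic acid (2-butanoyl-3,5-dihydroxy-4,4-dimethylcyclohexa-2,5-dien-1-one)
Conditions: NaOMe, MeI, MeOH, 0 °C → rt; dilute HCl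
Reagents that add atoms: iodomethane (4), CI
Why: Dearomatising double C-methylation of the acylphloroglucinol phenoxide at one ring carbon is the established route to acylfilicinic acids, the gem-dimethyl trione being stabilised as a vinylogous acid anion.

Step 3
Reactants: 1 phloroglucinol; 6 propionyl chloride
Product: 7 1-(2,4,6-trihydroxyphenyl)propan-1-one (propionylphloroglucinol)
Conditions: AlCl3, PhNO2–CH2Cl2, 0 °C → rt; ice/HCl
Reagents that add atoms: propionyl chloride (6), CCC(=O)Cl
Why: Friedel–Crafts mono-acylation of phloroglucinol, as in step 1.

Step 4
Reactants: 7 propionylphloroglucinol; 4 iodomethane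
Product: 8 propionylfilicinic acid (3,5-dihydroxy-4,4-dimethyl-2-propanoylcyclohexa-2,5-dien-1-one)
Conditions: NaOMe, MeI, MeOH, 0 °C → rt; dilute HCl
Reagents that add atoms: iodomethane (4), CI
Why: Dearomatising gem-dimethylation, as in step 2.

Step 5
Reactants: 5 butyrylfilicinic acid; 9 1,5-dichloropentan-3-one (excess)
Product: 11 2-butanoyl-3,5-dihydroxy-4,4-dimethyl-6-(3-oxopent-4-en-1-yl)cyclohexa-2,5-dien-1-one (mono-adduct enone), via divinyl ketone 10 (not isolated)
Conditions: 9 (4 equiv), Et3N, THF, 0 °C; then 5 added slowly, 0 °C → rt; volatiles removed cold; cold aqueous citric acid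
Reagents that add atoms: 1,5-dichloropentan-3-one (9), O=C(CCCl)CCCl
Why: Et3N removes two HCl from the bis(beta-chloro) ketone by E1cB elimination to release divinyl ketone, the soft trione carbanion adds to it at its only unsubstituted ring carbon (Michael addition), and the excess of dienone with slow addition of 5 should hold the reaction at mono-addition.

Step 6
Reactants: 11 mono-adduct enone; 8 propionylfilicinic acid
Product: 12 1-(5-butanoyl-2,4-dihydroxy-3,3-dimethyl-6-oxocyclohexa-1,4-dien-1-yl)-5-(2,4-dihydroxy-3,3-dimethyl-6-oxo-5-propanoylcyclohexa-1,4-dien-1-yl)pentan-3-one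
Conditions: Et3N, MeCN, 0 °C → rt; cold aqueous citric acid
Reagents that add atoms: none
Why: Michael addition of the second trione carbanion to the remaining vinyl ketone under mild amine base at low temperature, chosen so that retro-Michael exchange of the two nearly identical trione arms does not set in.

Step 7
Reactants: 12 bis(trione) pentan-3-one; 13 methyl 3-chloro-3-oxopropanoate (methyl malonyl chloride)
Product: 16 des-butyryl trimer (ring B is a 2,4-disubstituted phloroglucinol carrying the ring A trione-methyl group at C2 and the ring C trione-methyl group at C4), via ring-A-side dioxo ester 14 (not isolated), via ring-C-side dioxo ester 15 (not isolated)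
Conditions: MgBr2·OEt2, i-Pr2NEt (excess), CH2Cl2, 0 °C; 13 (excess) added slowly, 0 °C → rt; evaporate; NaOMe (excess), MeOH, argon, rt → 45 °C; cold 1 M HCl
Reagents that add atoms: methyl malonyl chloride (13), COC(=O)CC(=O)Cl
Why: Proposed new method: with MgBr2·OEt2 and i-Pr2NEt the two trione units are held as magnesium chelates and the central ketone is soft-enolised, its magnesium enolate is C-acylated at either alpha-CH2 by 13 (directly or by acyl relay from a trione enol ester, which is an active ester) to give the 2-substituted methyl 3,5-dioxo esters 14 and 15, and NaOMe then lets the other alpha-CH2 attack the ester so that the resulting 2,4-dialkylcyclohexane-1,3,5-trione tautomerises to the phloroglucinol. The closest known reactions are the soft-enolisation C-acylation of simple ketones by acid chlorides (MgBr2·OEt2, i-Pr2NEt) and the Claisen cyclisation of methyl 3,5-dioxohexanoate to phloroglucinol, and their union on a dialkyl ketone as one [3+3] benzannulation beside acidic triones is new. Ring B closes by a 6-exo-trig acyl substitution (Dieckmann-type, enolate carbon inside the forming ring), which makes the two bonds between the bridge-bearing carbons and the outer C–OH carbons. No stereocentre is set, since the CH centre of 14 and 15 is racemic, labile and erased on aromatisation. The step needs C-acylation at the ketone alpha-carbons and not on the triones, which is secured because every trione ring carbon is already substituted (acyl, gem-dimethyl, alkyl chain) so that only enol esters can form there and methoxide cleaves them, while the anionic triones are too electron-rich to accept a Robinson-type aldol, and the choice between the two alpha-carbons does not matter because 14 and 15 converge on 16. A 4-hydroxy-2-pyranone formed by O-attack on the ester would be reopened by methoxide to the same dioxo ester, so aromatisation to ring B is the only irreversible exit.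

Step 8
Reactants: 16 des-butyryl trimer; 2 butyryl chloride
Product: 17 target trimer (ring B = 3,5-bis(trione-methyl)-2,4,6-trihydroxybutyrophenone)
Conditions: n-PrCOCl, AlCl3 (excess), PhNO2–CH2Cl2, 0 °C → rt; ice/1 M HCl
Reagents that add atoms: butyryl chloride (2), CCCC(=O)Cl
Why: Friedel–Crafts acylation at the single free CH of the 2,4-dialkylphloroglucinol ring B, the most electron-rich carbon of the molecule, while aluminium chelation of the two acyltrione units should shield their oxygens from acylation.

**Compound list**
1 | phloroglucinol | Oc1cc(O)cc(O)c1 | starting material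
2 | butyryl chloride | CCCC(=O)Cl | starting material
3 | 1-(2,4,6-trihydroxyphenyl)butan-1-one | CCCC(=O)c1c(O)cc(O)cc1O | intermediate
4 | iodomethane | CI | starting material
5 | butyrylfilicinic acid | CCCC(=O)C1=C(O)C(C)(C)C(O)=CC1=O | intermediate
6 | propionyl chloride | CCC(=O)Cl | starting material
7 | 1-(2,4,6-trihydroxyphenyl)propan-1-one | CCC(=O)c1c(O)cc(O)cc1O | intermediate
8 | propionylfilicinic acid | CCC(=O)C1=C(O)C(C)(C)C(O)=CC1=O | intermediate
9 | 1,5-dichloropentan-3-one | O=C(CCCl)CCCl | starting material
10 | divinyl ketone (penta-1,4-dien-3-one), formed in the flask | C=CC(=O)C=C | intermediate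
11 | mono-adduct enone, 6-(3-oxopent-4-en-1-yl)butyrylfilicinic acid | C=CC(=O)CCC1=C(O)C(C)(C)C(O)=C(C(=O)CCC)C1=O | intermediate
12 | pentan-3-one bearing the ring A trione at C1 and the ring C trione at C5 | O=C(CCC1=C(O)C(C)(C)C(O)=C(C(=O)CCC)C1=O)CCC1=C(O)C(C)(C)C(O)=C(C(=O)CC)C1=O | intermediate
13 | methyl 3-chloro-3-oxopropanoate (methyl malonyl chloride) | COC(=O)CC(=O)Cl | starting material
14 | methyl 3,5-dioxo ester acylated next to the ring A arm (racemic at the CH between the two ketones, not isolated) | COC(=O)CC(=O)C(CC1=C(O)C(C)(C)C(O)=C(C(=O)CCC)C1=O)C(=O)CCC1=C(O)C(C)(C)C(O)=C(C(=O)CC)C1=O | intermediate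
15 | methyl 3,5-dioxo ester acylated next to the ring C arm (racemic at the CH between the two ketones, not isolated) | COC(=O)CC(=O)C(CC1=C(O)C(C)(C)C(O)=C(C(=O)CC)C1=O)C(=O)CCC1=C(O)C(C)(C)C(O)=C(C(=O)CCC)C1=O | intermediate
16 | trimer lacking the ring B butyryl group | CCCC(=O)C1=C(O)C(C)(C)C(O)=C(Cc2c(O)cc(O)c(CC3=C(O)C(C)(C)C(O)=C(C(=O)CC)C3=O)c2O)C1=O | intermediate
17 | target trimer (no stereocentres) | CCCC(=O)C1=C(O)C(C)(C)C(O)=C(Cc2c(O)c(CC3=C(O)C(C)(C)C(O)=C(C(=O)CC)C3=O)c(O)c(C(=O)CCC)c2O)C1=O | target

**Step count**
Total: 8 steps. Longest linear sequence: 6 steps (steps 1, 2, 5, 6, 7, 8).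

**Steps most likely to fail**

1. Step 7 (proposed new method).
   - What may go wrong: the acid chloride may be used up by O-acylation of the trione enolates and by ketene formation before the ketone is C-acylated. Methoxide may cleave the dioxo ester by retro-Claisen faster than the ring closes. Alkaline exchange of the methylene bridges in the product may scramble the butyryl and propionyl arms into homologues that are hard to separate.
   - Fallback (known chemistry): it sets out from 3 and 5 and comes back to the route at 17, so steps 5 to 8 are bypassed. Butyrylphloroglucinol 3 and butyrylfilicinic acid 5 would be joined with aqueous formaldehyde in dilute aqueous KOH at 0 °C → rt to give the methylene-bridged dimer flavaspidic acid BB F1, separated from the symmetrical dimers. F1 and propionylfilicinic acid 8 would then be bridged at the last free ring B carbon under the same formaldehyde/KOH conditions to give 17.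

2. Step 8.
   - What may go wrong: AlCl3 may cleave or shift the methylene bridges, and O-acylation of the enols and phenols may compete with C-acylation.
   - Fallback: it sets out from 16 and comes back at 17. A Houben–Hoesch reaction of 16 with butyronitrile, ZnCl2 and HCl gas in Et2O at 0 °C should give the ketimine hydrochloride F2 at the free ring B carbon. Warming F2 in water at 60–80 °C should hydrolyse it to 17.

3. Step 5.
   - What may go wrong: a second conjugate addition on the bifunctional dienone and polymerisation of divinyl ketone may compete with mono-addition.
   - Fallback: it sets out from 5 and comes back at 11. Michael addition of 5 to acrolein (catalytic Et3N, THF, 0 °C) would give the aldehyde F3, which may sit as its cyclic lactol. Addition of excess CH2=CHMgBr (THF, −78 → 0 °C, the trione being protected as its magnesium dianion) would give the racemic allylic alcohol F4. Oxidation of F4 with MnO2 in CH2Cl2 at rt would give enone 11.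

**Further compounds**
F1 | step 7 | flavaspidic acid BB (butyrylfilicinic acid–CH2–butyrylphloroglucinol) | CCCC(=O)C1=C(O)C(C)(C)C(O)=C(Cc2c(O)cc(O)c(C(=O)CCC)c2O)C1=O
F2 | step 8 | ring B butyl ketimine of the target, as hydrochloride | CCCC(=N)c1c(O)c(CC2=C(O)C(C)(C)C(O)=C(C(=O)CCC)C2=O)c(O)c(CC2=C(O)C(C)(C)C(O)=C(C(=O)CC)C2=O)c1O.Cl
F3 | step 5 | 3-(5-butanoyl-2,4-dihydroxy-3,3-dimethyl-6-oxocyclohexa-1,4-dien-1-yl)propanal | O=CCCC1=C(O)C(C)(C)C(O)=C(C(=O)CCC)C1=O
F4 | step 5 | racemic 2-butanoyl-3,5-dihydroxy-6-(3-hydroxypent-4-en-1-yl)-4,4-dimethylcyclohexa-2,5-dien-1-one | C=CC(O)CCC1=C(O)C(C)(C)C(O)=C(C(=O)CCC)C1=O
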